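**Retrosynthetic overview**
- The strategy rests on the substitution pattern of the benzene ring (the only ring): C1 (OH) lies between C2 (side chain C1'–C16') and C6 (CH3), while C4 (OH) lies between C3–H and C5–H. A propenyl(methoxy)carbene, one CO and a terminal alkyne assemble exactly this pattern.
- The arene is therefore built last, forming C3–C4, C1–C2 and C1–C6 from pentacarbonyl[(E)-1-methoxybut-2-enylidene]chromium and a C22 terminal alkyne that already carries the whole chain.
- The ring oxygens emerge differentiated (C1–OH, C4–OCH3); oxidative demethylation to the quinone, desilylation and dithionite reduction finish the synthesis.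
- The alkyne comes from copper-catalysed ethynylation of the C1' allylic bromide. That bromide derives from the product of an enantioselective vinylogous Mukaiyama aldol between (2E,6E)-farnesal (C5'–C16') and the silyl dienolate of ethyl 3-methylbut-2-enoate (C1'–C4'), which sets 5'S and the 2'E olefin.

Key step: step 9

Assumption: the (S,S)-bisphosphoramide is taken to direct the dienolate to the Si face of the enal carbonyl, the face that gives 5S; the sense is to be confirmed by Mosher ester analysis of the aldol product, and the equally accessible antipodal catalyst is used if it proves opposite.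

Step 1
Reactants: 1 (2E,6E)-farnesol
Product: 2 (2E,6E)-3,7,11-trimethyldodeca-2,6,10-trienal (farnesal)
Conditions: activated MnO2 (excess), hexane, rt
Reagents that add atoms: none
Why: Allylic oxidation with MnO2 converts only the allylic alcohol to the enal, leaves the isolated trisubstituted olefins alone and keeps the 2E geometry.

Step 2
Reactants: 3 ethyl 3-methylbut-2-enoate
Product: 4 tert-butyl[(1-ethoxy-3-methylbuta-1,3-dien-1-yl)oxy]dimethylsilane (ketene acetal geometry not controlled and not relayed to later compounds)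
Conditions: LiN(iPr)2, THF, −78 °C; then TBSCl, DMPU, −78 °C → rt
Reagents that add atoms: tert-butyldimethylsilyl chloride, CC(C)(C)[Si](C)(C)Cl
Why: Kinetic γ-deprotonation of the β,β-dimethylacrylate gives the extended lithium dienolate, which is trapped on oxygen (silyl ketene acetal formation).

Step 3
Reactants: 2 (2E,6E)-farnesal; 4 silyl dienolate
Product: 6 ethyl (2E,5S,6E,10E)-5-hydroxy-3,7,11,15-tetramethylhexadeca-2,6,10,14-tetraenoate, via trichlorosilyl aldolate 5 (not isolated)
Conditions: SiCl4 (1.1 equiv), (S,S)-bisphosphoramide (5 mol %; two P=O units, each built on (S)-N,N'-dimethyl-1,1'-binaphthyl-2,2'-diamine, joined through N-methyl nitrogens by a pentane-1,5-diyl tether), iPr2NEt (10 mol %), CH2Cl2, −78 °C; then sat. aq. NaHCO3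
Reagents that add atoms: none
Why: In this catalytic enantioselective vinylogous Mukaiyama aldol the chiral phosphoramide-bound trichlorosilyl cation activates the enal, and the dienolate attacks through its γ-carbon on the Si face exposed by the catalyst, which sets 5S and, through an open transition state, the 2E enoate.

Step 4
Reactants: 6 hydroxy ester
Product: 7 ethyl (2E,5S,6E,10E)-5-(tert-butyldimethylsilyloxy)-3,7,11,15-tetramethylhexadeca-2,6,10,14-tetraenoate
Conditions: TBSCl, imidazole, DMF, rt
Reagents that add atoms: tert-butyldimethylsilyl chloride, CC(C)(C)[Si](C)(C)Cl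
Why: Imidazole-promoted silylation protects the secondary allylic alcohol without touching the enoate or the stereocentre.

Step 5
Reactants: 7 silyloxy ester
Product: 8 (2E,5S,6E,10E)-5-(tert-butyldimethylsilyloxy)-3,7,11,15-tetramethylhexadeca-2,6,10,14-tetraen-1-ol
Conditions: iBu2AlH (2.5 equiv), CH2Cl2, −78 °C; aq. potassium sodium tartrate
Reagents that add atoms: none
Why: 1,2-Reduction of the α,β-unsaturated ester by the aluminium hydride gives the allylic alcohol with the olefin geometry and the silyl ether intact.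

Step 6
Reactants: 8 allylic alcohol
Product: 10 (2E,5S,6E,10E)-1-bromo-5-(tert-butyldimethylsilyloxy)-3,7,11,15-tetramethylhexadeca-2,6,10,14-tetraene (used crude), via allylic mesylate 9 (not isolated)
Conditions: MsCl, Et3N, THF, −45 °C; then LiBr, THF, −45 → 0 °C
Reagents that add atoms: lithium bromide, [Li+].[Br-]
Why: Mesylation followed by direct displacement with bromide at low temperature gives the primary allylic bromide without allylic transposition or E/Z scrambling.

Step 7
Reactants: 10 allylic bromide
Product: 11 (7S,4E,8E,12E)-7-(tert-butyldimethylsilyloxy)-5,9,13,17-tetramethyloctadeca-4,8,12,16-tetraen-1-yne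
Conditions: HC≡CMgBr (3 equiv), CuCl (10 mol %), THF, 0 °C → rt
Reagents that add atoms: ethynylmagnesium bromide, C#C[Mg]Br
Why: Copper-catalysed coupling of an alkynyl Grignard reagent with a prenyl-type bromide occurs at the primary α-carbon because the γ-carbon is fully substituted, giving the skipped enyne with the E olefin retained.

Step 8
Reactants: 12 (E)-1-bromoprop-1-ene; 13 chromium hexacarbonyl
Product: 16 pentacarbonyl[(E)-1-methoxybut-2-enylidene]chromium, via (E)-prop-1-enyllithium 14 (not isolated), via lithium acylchromate 15 (not isolated)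
Conditions: tBuLi (2 equiv), Et2O, −78 °C; Cr(CO)6, Et2O, −78 °C → rt; then Me3OBF4, CH2Cl2–H2O, 0 °C
Reagents that add atoms: trimethyloxonium tetrafluoroborate, C[O+](C)C.F[B-](F)(F)F
Why: This is the Fischer carbene synthesis: bromine–lithium exchange with retention of olefin geometry, addition of the alkenyllithium to a CO ligand and O-methylation of the acylchromate.

Step 9
Reactants: 11 terminal alkyne; 16 carbene complex (1.5 equiv)
Product: 18 2-[(2E,5S,6E,10E)-5-(tert-butyldimethylsilyloxy)-3,7,11,15-tetramethylhexadeca-2,6,10,14-tetraenyl]-4-methoxy-6-methylphenol, via tricarbonylchromium arene complex 17 (not isolated)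
Conditions: THF (0.05 M, degassed), 50 °C, Ar; then air, Et2O, rt
Reagents that add atoms: none
Why: Thermal loss of one CO from 16 frees a site for the alkyne, which inserts into the Cr=C bond with its CH terminus bonding to the carbene carbon (C3–C4); CO insertion at the substituted alkyne carbon (C1–C2) then gives a chromium-bound dienylketene. The ketene carbon and the CH3-bearing propenyl carbon close the six-membered ring by 6π-electrocyclisation (C1–C6), and the cyclohexadienone tautomerises to the Cr(CO)3-bound 4-methoxyphenol 17, from which air removes the metal. This is the Dötz benzannulation of an alkenyl(alkoxy)carbene complex of zerovalent chromium with a terminal alkyne, a well-documented reaction type. No stereocentre is formed, and C5' is remote and untouched. The selectivity needed is the orientation of alkyne insertion, which sterics secure: the substituted alkyne carbon ends next to the CO-derived carbon, so the chain is ortho to OH and meta to CH3. Chemoselectivity rests on the inertness of unactivated trisubstituted olefins towards the carbene at 50 °C, on the 1,4-enyne spacing (cyclopropanation after insertion would need a bicyclobutane) and on the alkenyl carbene in THF, which favours phenol over cyclobutenone formation.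

Step 10
Reactants: 18 4-methoxyphenol
Product: 19 2-[(2E,5S,6E,10E)-5-(tert-butyldimethylsilyloxy)-3,7,11,15-tetramethylhexadeca-2,6,10,14-tetraenyl]-6-methyl-1,4-benzoquinone
Conditions: (NH4)2Ce(NO3)6 (2.2 equiv), MeCN–THF–H2O, 0 °C, 10 min
Reagents that add atoms: water, O
Why: Oxidative demethylation: tetravalent cerium oxidises the p-methoxyphenol by two electrons, water adds at C4 and methanol is lost, and the reaction is fast enough at 0 °C for the silyl ether and the isolated olefins to survive.

Step 11
Reactants: 19 silyloxy quinone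
Product: 20 2-[(2E,5S,6E,10E)-5-hydroxy-3,7,11,15-tetramethylhexadeca-2,6,10,14-tetraenyl]-6-methyl-1,4-benzoquinone
Conditions: 48% aq. HF, MeCN–THF, 0 °C → rt (polypropylene vessel)
Reagents that add atoms: none
Why: Fluoride-driven Si–O cleavage (desilylation) under mildly acidic, non-basic conditions spares the base-sensitive prenylquinone and leaves the C5' configuration untouched.

Step 12
Reactants: 20 hydroxy quinone
Product: 21 2-[(2E,5S,6E,10E)-5-hydroxy-3,7,11,15-tetramethylhexadeca-2,6,10,14-tetraenyl]-6-methylbenzene-1,4-diol (CNP0314458.1)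
Conditions: Na2S2O4 (aq., excess), Et2O, rt, Ar (degassed solvents)
Reagents that add atoms: none
Why: Dithionite reduction of the quinone to the hydroquinone is a mild two-electron reduction that touches no other group, so the air-sensitive target is formed last and isolated under argon.

**Compound list**
1 | (2E,6E)-farnesol | CC(C)=CCC/C(C)=C/CC/C(C)=C/CO | starting material
2 | (2E,6E)-3,7,11-trimethyldodeca-2,6,10-trienal | CC(C)=CCC/C(C)=C/CC/C(C)=C/C=O | intermediate
3 | ethyl 3-methylbut-2-enoate | CCOC(=O)C=C(C)C | starting material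
4 | tert-butyl[(1-ethoxy-3-methylbuta-1,3-dien-1-yl)oxy]dimethylsilane | C=C(C)C=C(OCC)O[Si](C)(C)C(C)(C)C | intermediate
5 | ethyl (2E,5S,6E,10E)-3,7,11,15-tetramethyl-5-(trichlorosilyloxy)hexadeca-2,6,10,14-tetraenoate | CC(C)=CCC/C(C)=C/CC/C(C)=C/[C@@H](O[Si](Cl)(Cl)Cl)C/C(C)=C/C(=O)OCC | intermediate (not isolated)
6 | ethyl (2E,5S,6E,10E)-5-hydroxy-3,7,11,15-tetramethylhexadeca-2,6,10,14-tetraenoate | CC(C)=CCC/C(C)=C/CC/C(C)=C/[C@@H](O)C/C(C)=C/C(=O)OCC | intermediate
7 | ethyl (2E,5S,6E,10E)-5-(tert-butyldimethylsilyloxy)-3,7,11,15-tetramethylhexadeca-2,6,10,14-tetraenoate | CC(C)=CCC/C(C)=C/CC/C(C)=C/[C@@H](O[Si](C)(C)C(C)(C)C)C/C(C)=C/C(=O)OCC | intermediate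
8 | (2E,5S,6E,10E)-5-(tert-butyldimethylsilyloxy)-3,7,11,15-tetramethylhexadeca-2,6,10,14-tetraen-1-ol | CC(C)=CCC/C(C)=C/CC/C(C)=C/[C@@H](O[Si](C)(C)C(C)(C)C)C/C(C)=C/CO | intermediate
9 | (2E,5S,6E,10E)-5-(tert-butyldimethylsilyloxy)-3,7,11,15-tetramethylhexadeca-2,6,10,14-tetraenyl methanesulfonate | CC(C)=CCC/C(C)=C/CC/C(C)=C/[C@@H](O[Si](C)(C)C(C)(C)C)C/C(C)=C/COS(C)(=O)=O | intermediate (not isolated)
10 | (2E,5S,6E,10E)-1-bromo-5-(tert-butyldimethylsilyloxy)-3,7,11,15-tetramethylhexadeca-2,6,10,14-tetraene | CC(C)=CCC/C(C)=C/CC/C(C)=C/[C@@H](O[Si](C)(C)C(C)(C)C)C/C(C)=C/CBr | intermediate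
11 | (7S,4E,8E,12E)-7-(tert-butyldimethylsilyloxy)-5,9,13,17-tetramethyloctadeca-4,8,12,16-tetraen-1-yne | CC(C)=CCC/C(C)=C/CC/C(C)=C/[C@@H](O[Si](C)(C)C(C)(C)C)C/C(C)=C/CC#C | intermediate
12 | (E)-1-bromoprop-1-ene | C/C=C/Br | starting material
13 | chromium hexacarbonyl | O=C=[Cr](=C=O)(=C=O)(=C=O)(=C=O)=C=O | starting material
14 | (E)-prop-1-enyllithium | C/C=C/[Li] | intermediate (not isolated)
15 | lithium pentacarbonyl[(E)-1-oxidobut-2-enylidene]chromate | [Li+].[O-]C(/C=C/C)=[Cr](=C=O)(=C=O)(=C=O)(=C=O)=C=O | intermediate (not isolated)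
16 | pentacarbonyl[(E)-1-methoxybut-2-enylidene]chromium | COC(/C=C/C)=[Cr](=C=O)(=C=O)(=C=O)(=C=O)=C=O | intermediate
17 | tricarbonyl(η6-arene)chromium complex of phenol 18 (Cr(CO)3 bound to the benzene ring; written as two fragments) | CC(C)=CCC/C(C)=C/CC/C(C)=C/[C@@H](O[Si](C)(C)C(C)(C)C)C/C(C)=C/Cc1cc(OC)cc(C)c1O.O=C=[Cr](=C=O)=C=O | intermediate (not isolated)
18 | 2-[(2E,5S,6E,10E)-5-(tert-butyldimethylsilyloxy)-3,7,11,15-tetramethylhexadeca-2,6,10,14-tetraenyl]-4-methoxy-6-methylphenol | CC(C)=CCC/C(C)=C/CC/C(C)=C/[C@@H](O[Si](C)(C)C(C)(C)C)C/C(C)=C/Cc1cc(OC)cc(C)c1O | intermediate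
19 | 2-[(2E,5S,6E,10E)-5-(tert-butyldimethylsilyloxy)-3,7,11,15-tetramethylhexadeca-2,6,10,14-tetraenyl]-6-methyl-1,4-benzoquinone | CC(C)=CCC/C(C)=C/CC/C(C)=C/[C@@H](O[Si](C)(C)C(C)(C)C)C/C(C)=C/CC1=CC(=O)C=C(C)C1=O | intermediate
20 | 2-[(2E,5S,6E,10E)-5-hydroxy-3,7,11,15-tetramethylhexadeca-2,6,10,14-tetraenyl]-6-methyl-1,4-benzoquinone | CC(C)=CCC/C(C)=C/CC/C(C)=C/[C@@H](O)C/C(C)=C/CC1=CC(=O)C=C(C)C1=O | intermediate
21 | 2-[(2E,5S,6E,10E)-5-hydroxy-3,7,11,15-tetramethylhexadeca-2,6,10,14-tetraenyl]-6-methylbenzene-1,4-diol | CC(C)=CCC/C(C)=C/CC/C(C)=C/[C@@H](O)C/C(C)=C/Cc1cc(O)cc(C)c1O | target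

**Step count**
Total: 12 steps. Longest linear sequence: 10 steps (1, 3, 4, 5, 6, 7, 9, 10, 11, 12 from farnesol).

**Steps most likely to fail**

Step 9 (benzannulation). After alkyne insertion the vinylcarbene may take up a second alkyne or close without the propenyl carbon (cyclobutenone or furan pathways), and the terminal alkyne may oligomerise, so conversion to the phenol may stay low. The fallback sets out from bromide 10 and comes back at quinone 19. Commercial 4-methoxy-2-methylphenol is brominated at its only free ortho position (NBS, MeCN, 0 °C) to 2-bromo-4-methoxy-6-methylphenol F1, which is O-methylated (MeI, K2CO3, acetone) to 1-bromo-2,5-dimethoxy-3-methylbenzene F2. Bromine–lithium exchange (nBuLi, THF, −78 °C), transmetalation with CuBr·SMe2 and alkylation of the arylcopper with 10 at its primary carbon give tert-butyl{[(2E,5S,6E,10E)-1-(2,5-dimethoxy-3-methylphenyl)-3,7,11,15-tetramethylhexadeca-2,6,10,14-tetraen-5-yl]oxy}dimethylsilane F3. Oxidative demethylation of F3 with (NH4)2Ce(NO3)6 (MeCN–H2O, 0 °C) delivers 19, and steps 11 and 12 follow unchanged.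

Step 3 (asymmetric vinylogous aldol). Facial discrimination on a β,β-disubstituted enal may be insufficient, and the Lewis acid may erode the enal geometry or divert the dienolate to α-attack. The fallback sets out from 2 and 4 and comes back at 6. A BF3·OEt2-promoted vinylogous Mukaiyama aldol (CH2Cl2, −78 °C) gives racemic ethyl (2E,6E,10E)-5-hydroxy-3,7,11,15-tetramethylhexadeca-2,6,10,14-tetraenoate F4. MnO2 (CH2Cl2, rt) oxidises this allylic alcohol under neutral conditions to ethyl (2E,6E,10E)-3,7,11,15-tetramethyl-5-oxohexadeca-2,6,10,14-tetraenoate F5. Corey–Bakshi–Shibata reduction with the (R)-configured B-methyl oxazaborolidine (from (R)-diphenylprolinol) and catecholborane (toluene, −78 °C), in which the alkenyl group acts as the large substituent, returns 6 with the 5S configuration.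

Step 7 (ethynylation). The alkynyl nucleophile may attack at the γ-carbon, the acetylene may be alkylated twice, or the allylic bromide may homocouple. The fallback sets out from 10 and comes back at 11. (Trimethylsilyl)ethynylmagnesium bromide (from trimethylsilylacetylene and EtMgBr) with CuBr·SMe2 in THF gives tert-butyldimethyl{[(7S,4E,8E,12E)-5,9,13,17-tetramethyl-1-(trimethylsilyl)octadeca-4,8,12,16-tetraen-1-yn-7-yl]oxy}silane F6; the silyl cap rules out double alkylation and its bulk favours attack at the primary carbon. K2CO3 in MeOH at rt then removes only the alkynyl silyl group and gives 11.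

Further compounds
F1 | step 9 | 2-bromo-4-methoxy-6-methylphenol | Cc1cc(OC)cc(Br)c1O
F2 | step 9 | 1-bromo-2,5-dimethoxy-3-methylbenzene | Cc1cc(OC)cc(Br)c1OC
F3 | step 9 | tert-butyl{[(2E,5S,6E,10E)-1-(2,5-dimethoxy-3-methylphenyl)-3,7,11,15-tetramethylhexadeca-2,6,10,14-tetraen-5-yl]oxy}dimethylsilane | CC(C)=CCC/C(C)=C/CC/C(C)=C/[C@@H](O[Si](C)(C)C(C)(C)C)C/C(C)=C/Cc1cc(OC)cc(C)c1OC
F4 | step 3 | racemic ethyl (2E,6E,10E)-5-hydroxy-3,7,11,15-tetramethylhexadeca-2,6,10,14-tetraenoate | CC(C)=CCC/C(C)=C/CC/C(C)=C/C(O)C/C(C)=C/C(=O)OCC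
F5 | step 3 | ethyl (2E,6E,10E)-3,7,11,15-tetramethyl-5-oxohexadeca-2,6,10,14-tetraenoate | CC(C)=CCC/C(C)=C/CC/C(C)=C/C(=O)C/C(C)=C/C(=O)OCC
F6 | step 7 | tert-butyldimethyl{[(7S,4E,8E,12E)-5,9,13,17-tetramethyl-1-(trimethylsilyl)octadeca-4,8,12,16-tetraen-1-yn-7-yl]oxy}silane | CC(C)=CCC/C(C)=C/CC/C(C)=C/[C@@H](O[Si](C)(C)C(C)(C)C)C/C(C)=C/CC#C[Si](C)(C)C
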